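**Plan**
- Retrosynthetic cuts: lower pyran at O1–C2 (Mitsunobu), C2–O/C3–O (osmylation of a Z-alkene), C4–C3 (alkynylation) and C4a–C4 (ortho-formylation); upper pyran at O1–C2/C2–H (reductive etherification), C2–aryl (Grignard), C3–O (enolate oxidation) and at O1 itself (C8a–O1 and O1–C2, oxygen insertion); then indanone C1–C2 (hydroacylation) and the aryl–vinyl bond (Suzuki).
- Forward: gallacetophenone and 2,3-dihydroxybenzaldehyde are joined to a 1,1-diarylethene; rings arise in the order indanone carbocycle → dihydrocoumarin lactone → upper pyran → lower pyran.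
- Enabling feature: deleting O1 from the upper pyran ring leaves a 3-arylindan-1-one. Its C3 (= upper C4, the diarylmethine) is set by catalysis, and its aryl carbon C7a (= upper C8a, next to the C8 oxygen) migrates to oxygen.
- Stereochemistry: upper C4 from Rh–BINAP hydroacylation, upper C3 trans to it by enolate hydroxylation, upper C2 by axial hydride delivery. Lower C4 comes from Zn–ProPhenol alkynylation; lower C3 and C2 are relayed from it by osmylation anti to the allylic silyl ether and Mitsunobu inversion.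
- Protecting groups: benzyl throughout; one PMB on the oxygen that becomes lower O1; TBS on the lower phenol and lower C4–OH.

Key step: step 9

Remarks. Read from the SMILES, the target is (2S,3R,4S), all-trans, in the upper unit and (2R,3R,4R), all-cis, in the lower unit. Abbreviations: Bn = benzyl, PMB = 4-methoxybenzyl, TBS = tert-butyldimethylsilyl, ArL = 2,3-bis(benzyloxy)-4-(4-methoxybenzyloxy)phenyl. Fl = (2S,3R)-3,7,8-tris(benzyloxy)-2-[4-(benzyloxy)phenyl]chroman-4-yl with H-2/H-3 trans and H-3/H-4 trans (the protected upper unit). The CIP letter at C4 of Fl changes with the lower-ring substituents, so the SMILES are definitive.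
Assumption: the ligand antipodes named ((S)-BINAP, (S,S)-ProPhenol) are assigned by analogy with accepted models for the drawn products; if induction proves opposite, the mirror-image ligand is used with no other change.

**Step 1**
Reactants: 1 2,3,4-trihydroxyacetophenone
Product: 2 1-[2,3-dihydroxy-4-(4-methoxybenzyloxy)phenyl]ethanone
Conditions: PMBCl (1.05 equiv), NaHCO3, NaI (cat.), DMF, 40 °C
Reagents that add atoms: 4-methoxybenzyl chloride, COc1ccc(CCl)cc1
Why: Williamson etherification in which the 4-OH (para to the acetyl group, most acidic) should react first, because the 2-OH is locked in a hydrogen bond to the carbonyl and the 3-OH is the least acidic.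

**Step 2**
Reactants: 2 1-[2,3-dihydroxy-4-(4-methoxybenzyloxy)phenyl]ethanone
Product: 3 1-ArL-ethanone (1-[2,3-bis(benzyloxy)-4-(4-methoxybenzyloxy)phenyl]ethanone)
Conditions: BnBr (2.4 equiv), K2CO3, DMF, 60 °C
Reagents that add atoms: benzyl bromide, BrCc1ccccc1
Why: Williamson etherification of the two remaining phenols under forcing carbonate conditions, leaving the oxygen destined to become lower O1 as the only PMB ether.

**Step 3**
Reactants: 3 1-ArL-ethanone
Product: 5 1-ArL-vinyl trifluoromethanesulfonate, via potassium enolate 4 (not isolated)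
Conditions: KN(SiMe3)2, THF, −78 °C; PhNTf2, −78 → 0 °C
Reagents that add atoms: N-phenylbis(trifluoromethanesulfonimide), O=S(=O)(N(c1ccccc1)S(=O)(=O)C(F)(F)F)C(F)(F)F
Why: the methyl ketone has a single enolisable site, and O-sulfonylation of its kinetic enolate is the standard route to 1-arylvinyl triflates.

**Step 4**
Reactants: 5 1-ArL-vinyl trifluoromethanesulfonate
Product: 6 2-(1-ArL-vinyl)-4,4,5,5-tetramethyl-1,3,2-dioxaborolane
Conditions: B2pin2, PdCl2(PPh3)2 (3 mol %), PPh3, KOPh, toluene, 50 °C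
Reagents that add atoms: bis(pinacolato)diboron, CC1(C)OB(OC1(C)C)B1OC(C)(C)C(C)(C)O1
Why: Miyaura borylation of an alkenyl triflate, with phenoxide as the mild base that suppresses homocoupling of the vinyl boronate formed.

**Step 5**
Reactants: 7 2,3-dihydroxybenzaldehyde
Product: 8 2,3-bis(benzyloxy)benzaldehyde
Conditions: BnBr (2.4 equiv), K2CO3, DMF, 60 °C
Reagents that add atoms: benzyl bromide, BrCc1ccccc1
Why: Williamson etherification of both phenols.

**Step 6**
Reactants: 8 2,3-bis(benzyloxy)benzaldehyde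
Product: 9 2,3-bis(benzyloxy)-6-bromobenzaldehyde
Conditions: NBS, DMF, rt, dark
Reagents that add atoms: N-bromosuccinimide, BrN1C(=O)CCC1=O
Why: electrophilic aromatic bromination should go para to the 3-benzyloxy group (C6), as for the corresponding dimethyl ether, because the 2-alkoxy group is twisted out of conjugation between CHO and the 3-substituent.

**Step 7**
Reactants: 9 2,3-bis(benzyloxy)-6-bromobenzaldehyde; 6 2-(1-ArL-vinyl)-4,4,5,5-tetramethyl-1,3,2-dioxaborolane
Product: 10 2,3-bis(benzyloxy)-6-(1-ArL-vinyl)benzaldehyde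
Conditions: Pd(OAc)2 (5 mol %), SPhos, K3PO4, toluene/H2O, 80 °C
Reagents that add atoms: none
Why: Suzuki–Miyaura coupling; the bromide ortho to the formyl group adds readily to palladium, and the biaryl phosphine copes with the ortho-substituted partners while the aldehyde is untouched.

**Step 8**
Reactants: 10 2,3-bis(benzyloxy)-6-(1-ArL-vinyl)benzaldehyde
Product: 11 (3R)-6,7-bis(benzyloxy)-3-ArL-indan-1-one
Conditions: [Rh((S)-BINAP)]BF4 (5 mol %), CH2Cl2, rt
Reagents that add atoms: none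
Why: enantioselective intramolecular alkene hydroacylation of a 2-(1-substituted vinyl)benzaldehyde: acyl C–H addition to rhodium, hydride transfer to the internal alkene carbon, and C–C reductive elimination from the six-membered acyl rhodacycle, with the BINAP-bound metal choosing the alkene face that sets C3 (the future upper C4).

**Step 9**
Reactants: 11 (3R)-6,7-bis(benzyloxy)-3-ArL-indan-1-one
Product: 12 (4S)-7,8-bis(benzyloxy)-4-ArL-3,4-dihydrocoumarin
Conditions: mCPBA (2.5 equiv), NaHCO3, CH2Cl2, 0 °C → rt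
Reagents that add atoms: 3-chloroperbenzoic acid, OOC(=O)c1cccc(Cl)c1
Why: The peracid adds to the C1 carbonyl to give the tetrahedral peroxy adduct, and the C1–C7a bond then shifts to the proximal peroxide oxygen as 3-chlorobenzoate leaves. This is the Baeyer–Villiger oxidation of 1-indanones to 3,4-dihydrocoumarins, a reaction type also known for 3-aryl-1-indanones. The six-membered lactone is not closed end to end but arises by ring expansion, the 1,2-shift inserting oxygen between C1 and C7a and so forming C8a–O1 and O1–C2 together. No stereocentre is created, and C3 of the indanone (C4 of the lactone) is neither the migrating carbon nor enolisable, so its configuration is carried over unchanged (the letter changes from R to S only through CIP priorities). The step needs migration of the aryl carbon C7a and not of the methylene C2; the higher migratory aptitude of an electron-rich aryl carbon bearing ortho and meta benzyloxy groups over a primary alkyl carbon should secure it. Hydrogencarbonate buffering keeps the PMB and benzyl ethers and the electron-rich rings intact.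

**Step 10**
Reactants: 12 (4S)-7,8-bis(benzyloxy)-4-ArL-3,4-dihydrocoumarin
Product: 14 (3R,4S)-7,8-bis(benzyloxy)-3-hydroxy-4-ArL-3,4-dihydrocoumarin, via sodium enolate 13 (not isolated)
Conditions: NaN(SiMe3)2, THF, −78 °C; 2-(phenylsulfonyl)-3-phenyloxaziridine, −78 °C; aq. NH4Cl
Reagents that add atoms: 2-(phenylsulfonyl)-3-phenyloxaziridine, O=S(=O)(N1OC1c1ccccc1)c1ccccc1
Why: enolate oxidation by an N-sulfonyloxaziridine; the oxidant should approach the lactone enolate anti to the pseudoaxial C4 aryl group, giving the 3,4-trans hydroxy lactone, and at −78 °C the aryl ester enolate should not fragment to a ketene.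

**Step 11**
Reactants: 14 (3R,4S)-7,8-bis(benzyloxy)-3-hydroxy-4-ArL-3,4-dihydrocoumarin
Product: 15 (3R,4S)-3,7,8-tris(benzyloxy)-4-ArL-3,4-dihydrocoumarin
Conditions: BnBr, Ag2O, 4 Å MS, CH2Cl2, rt, dark
Reagents that add atoms: benzyl bromide, BrCc1ccccc1
Why: silver-oxide-mediated Williamson benzylation, the usual non-basic way to etherify α-hydroxy esters without enolisation, epimerisation or opening of the aryl lactone.

**Step 12**
Reactants: 15 (3R,4S)-3,7,8-tris(benzyloxy)-4-ArL-3,4-dihydrocoumarin; 16 1-(benzyloxy)-4-bromobenzene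
Product: 19 (2R,3R)-2-(benzyloxy)-1-[4-(benzyloxy)phenyl]-3-[3,4-bis(benzyloxy)-2-hydroxyphenyl]-3-ArL-propan-1-one, via 4-(benzyloxy)phenylmagnesium bromide 17 (not isolated), via Weinreb amide 18 (not isolated)
Conditions: (a) MeNHOMe·HCl, iPrMgCl, THF, −20 °C; (b) 17 (from 16, Mg, THF), −20 → 0 °C; aq. NH4Cl
Reagents that add atoms: none
Why: Weinreb ketone synthesis telescoped from the lactone; the magnesium amide opens the reactive aryl ester to the N-methoxy-N-methylamide, whose chelated tetrahedral adduct with the aryl Grignard reagent survives until work-up, so the over-addition expected for direct attack on an aryl ester is avoided.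

**Step 13**
Reactants: 19 (2R,3R)-2-(benzyloxy)-1-[4-(benzyloxy)phenyl]-3-[3,4-bis(benzyloxy)-2-hydroxyphenyl]-3-ArL-propan-1-one
Product: 20 2,3-bis(benzyloxy)-4-Fl-phenol (upper unit 2S,3R,4S)
Conditions: Et3SiH (6 equiv), CF3CO2H, CH2Cl2, 0 °C → rt
Reagents that add atoms: none
Why: reductive etherification (hemiketal reduction as in C-aryl glycoside synthesis) in which the phenol closes onto the ketone, the resulting 2-aryl oxocarbenium ion takes hydride axially with the 3-benzyloxy and 4-aryl groups pseudoequatorial so that the new 2-aryl group ends equatorial (2,3-trans), and the same acid cleaves the PMB ether with the silane reducing its cation to 4-methylanisole.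

**Step 14**
Reactants: 20 2,3-bis(benzyloxy)-4-Fl-phenol
Product: 21 3,4-bis(benzyloxy)-5-Fl-2-hydroxybenzaldehyde
Conditions: (CH2O)n, MgCl2, Et3N, MeCN, reflux
Reagents that add atoms: paraformaldehyde (as formaldehyde), C=O
Why: magnesium-phenoxide-directed ortho-formylation (Casnati–Skattebøl), regiospecific because the molecule has one free phenol with one free ortho position (lower C4a), so the similarly activated upper C6 is not touched.

**Step 15**
Reactants: 21 3,4-bis(benzyloxy)-5-Fl-2-hydroxybenzaldehyde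
Product: 22 3,4-bis(benzyloxy)-2-(TBSO)-5-Fl-benzaldehyde
Conditions: TBSCl, imidazole, DMF, rt
Reagents that add atoms: tert-butyldimethylsilyl chloride, CC(C)(C)[Si](C)(C)Cl
Why: routine phenol silylation, needed because a free ortho-phenoxide would quench the zinc reagent and deactivate the aldehyde in the next step.

**Step 16**
Reactants: 22 3,4-bis(benzyloxy)-2-(TBSO)-5-Fl-benzaldehyde; 23 1-(benzyloxy)-4-ethynylbenzene
Product: 25 (1S)-1-[3,4-bis(benzyloxy)-2-(TBSO)-5-Fl-phenyl]-3-[4-(benzyloxy)phenyl]prop-2-yn-1-ol, via methyl(arylethynyl)zinc 24 (not isolated)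
Conditions: (S,S)-ProPhenol (20 mol %), Me2Zn, Ph3PO (40 mol %), toluene, 0 °C; aq. NH4Cl
Reagents that add atoms: none
Why: catalytic asymmetric alkynylation of an aryl aldehyde by the zinc catalyst formed in situ from ProPhenol and Me2Zn; the ligand directs alkynyl transfer to the Si face to give the (S)-carbinol (future lower C4), with the remote upper unit not expected to override it.

**Step 17**
Reactants: 25 (1S)-1-[3,4-bis(benzyloxy)-2-(TBSO)-5-Fl-phenyl]-3-[4-(benzyloxy)phenyl]prop-2-yn-1-ol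
Product: 26 (1S)-1-[3,4-bis(benzyloxy)-2-(TBSO)-5-Fl-phenyl]-3-[4-(benzyloxy)phenyl]-1-(TBSO)prop-2-yne
Conditions: TBSOTf, 2,6-lutidine, CH2Cl2, −78 → 0 °C
Reagents that add atoms: tert-butyldimethylsilyl trifluoromethanesulfonate, CC(C)(C)[Si](C)(C)OS(=O)(=O)C(F)(F)F
Why: silylation of the hindered secondary alcohol with the silyl triflate; the bis-silyl ether is also the point at which any phenol-to-alkoxide silyl migration from step 16 converges.

**Step 18**
Reactants: 26 (1S)-1-[3,4-bis(benzyloxy)-2-(TBSO)-5-Fl-phenyl]-3-[4-(benzyloxy)phenyl]-1-(TBSO)prop-2-yne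
Product: 27 (1S,2Z)-1-[3,4-bis(benzyloxy)-2-(TBSO)-5-Fl-phenyl]-3-[4-(benzyloxy)phenyl]-1-(TBSO)prop-2-ene
Conditions: H2 (1 atm), Pd/CaCO3 poisoned with Pb(OAc)2, quinoline, EtOAc, rt
Reagents that add atoms: none
Why: Lindlar semihydrogenation delivers both hydrogens to one face of the alkyne to give the Z-alkene, and the poisoned catalyst should leave the benzyl ethers alone.

**Step 19**
Reactants: 27 (1S,2Z)-1-[3,4-bis(benzyloxy)-2-(TBSO)-5-Fl-phenyl]-3-[4-(benzyloxy)phenyl]-1-(TBSO)prop-2-ene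
Product: 28 (1S,2S,3R)-3-[3,4-bis(benzyloxy)-2-(TBSO)-5-Fl-phenyl]-1-[4-(benzyloxy)phenyl]-3-(TBSO)propane-1,2-diol
Conditions: OsO4 (5 mol %), NMO, acetone/H2O, rt
Reagents that add atoms: N-methylmorpholine N-oxide, C[N+]1([O-])CCOCC1; water, O
Why: Upjohn syn-dihydroxylation; the Z geometry fixes the relation of the two new hydroxyls, and in the conformer with the allylic hydrogen in the alkene plane (least A(1,3) strain) osmium should attack anti to the allylic silyloxy group, following the empirical rule for allylic ethers, which places the new C3 oxygen erythro to the C4 oxygen (cis in the ring to come).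

**Step 20**
Reactants: 28 (1S,2S,3R)-3-[3,4-bis(benzyloxy)-2-(TBSO)-5-Fl-phenyl]-1-[4-(benzyloxy)phenyl]-3-(TBSO)propane-1,2-diol
Product: 29 (1S,2S,3R)-3-[3,4-bis(benzyloxy)-2-hydroxy-5-Fl-phenyl]-1-[4-(benzyloxy)phenyl]-3-(TBSO)propane-1,2-diol
Conditions: KHF2, MeOH, rt
Reagents that add atoms: none
Why: chemoselective desilylation; hydrogen difluoride in methanol cleaves aryl silyl ethers (phenoxide leaving group) while secondary alkyl silyl ethers persist, and its near-neutral medium avoids silyl migration onto the neighbouring diol.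

**Step 21**
Reactants: 29 (1S,2S,3R)-3-[3,4-bis(benzyloxy)-2-hydroxy-5-Fl-phenyl]-1-[4-(benzyloxy)phenyl]-3-(TBSO)propane-1,2-diol
Product: 30 (2R,3S,4R)-7,8-bis(benzyloxy)-2-[4-(benzyloxy)phenyl]-4-(TBSO)-6-Fl-chroman-3-ol (2,3-cis-3,4-cis; the 3S letter reflects the silyl ether priority)
Conditions: PPh3, DIAD, THF, 0 °C → rt
Reagents that add atoms: none
Why: intramolecular Mitsunobu etherification, as used to close flavan-3-ols from 1-(2-hydroxyaryl)-3-arylpropane-2,3-diols: the phenol displaces the activated benzylic hydroxyl with inversion in a six-membered closure, which turns the erythro diol from the Z-alkene into the 2,3-cis ring, and the silyl ether on C4 blocks ortho-quinone methide formation.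

**Step 22**
Reactants: 30 (2R,3S,4R)-7,8-bis(benzyloxy)-2-[4-(benzyloxy)phenyl]-4-(TBSO)-6-Fl-chroman-3-ol
Product: 31 (2R,3R,4R)-7,8-bis(benzyloxy)-2-[4-(benzyloxy)phenyl]-6-Fl-chroman-3,4-diol
Conditions: Bu4NF, THF, 0 °C → rt
Reagents that add atoms: none
Why: fluoride cleavage of the secondary silyl ether under non-acidic conditions, so that the ionisable benzylic C4–O bond is not put at risk.

**Step 23**
Reactants: 31 (2R,3R,4R)-7,8-bis(benzyloxy)-2-[4-(benzyloxy)phenyl]-6-Fl-chroman-3,4-diol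
Product: 32 (2R,3R,4R)-2-(4-hydroxyphenyl)-6-[(2S,3R,4S)-3,7,8-trihydroxy-2-(4-hydroxyphenyl)chroman-4-yl]chroman-3,4,7,8-tetrol (target)
Conditions: H2 (1 atm), Pd(OH)2/C, THF/MeOH, rt
Reagents that add atoms: none
Why: hydrogenolysis of the seven O-benzyl ethers under neutral conditions, as practised for benzylated oligoflavanoids, should leave the benzylic C2–O1 bonds and the C4 hydroxyl in place and touches no stereocentre.

**Compound list**
1 | 2,3,4-trihydroxyacetophenone | CC(=O)c1ccc(O)c(O)c1O | starting material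
2 | 1-[2,3-dihydroxy-4-(4-methoxybenzyloxy)phenyl]ethanone | CC(=O)c1ccc(OCc2ccc(OC)cc2)c(O)c1O | intermediate
3 | 1-[2,3-bis(benzyloxy)-4-(4-methoxybenzyloxy)phenyl]ethanone | CC(=O)c1ccc(OCc2ccc(OC)cc2)c(OCc2ccccc2)c1OCc1ccccc1 | intermediate
4 | potassium enolate of 3 (not isolated) | [K+].[O-]C(=C)c1ccc(OCc2ccc(OC)cc2)c(OCc2ccccc2)c1OCc1ccccc1 | intermediate
5 | 1-ArL-vinyl trifluoromethanesulfonate | C=C(OS(=O)(=O)C(F)(F)F)c1ccc(OCc2ccc(OC)cc2)c(OCc2ccccc2)c1OCc1ccccc1 | intermediate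
6 | 2-(1-ArL-vinyl)-4,4,5,5-tetramethyl-1,3,2-dioxaborolane | C=C(B1OC(C)(C)C(C)(C)O1)c1ccc(OCc2ccc(OC)cc2)c(OCc2ccccc2)c1OCc1ccccc1 | intermediate
7 | 2,3-dihydroxybenzaldehyde | O=Cc1cccc(O)c1O | starting material
8 | 2,3-bis(benzyloxy)benzaldehyde | O=Cc1cccc(OCc2ccccc2)c1OCc1ccccc1 | intermediate
9 | 2,3-bis(benzyloxy)-6-bromobenzaldehyde | O=Cc1c(Br)ccc(OCc2ccccc2)c1OCc1ccccc1 | intermediate
10 | 2,3-bis(benzyloxy)-6-(1-ArL-vinyl)benzaldehyde | O=Cc1c(C(=C)c2ccc(OCc3ccc(OC)cc3)c(OCc3ccccc3)c2OCc2ccccc2)ccc(OCc2ccccc2)c1OCc1ccccc1 | intermediate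
11 | (3R)-6,7-bis(benzyloxy)-3-ArL-indan-1-one | O=C1C[C@@H](c2ccc(OCc3ccc(OC)cc3)c(OCc3ccccc3)c2OCc2ccccc2)c2ccc(OCc3ccccc3)c(OCc3ccccc3)c12 | intermediate
12 | (4S)-7,8-bis(benzyloxy)-4-ArL-3,4-dihydrocoumarin | O=C1C[C@@H](c2ccc(OCc3ccc(OC)cc3)c(OCc3ccccc3)c2OCc2ccccc2)c2ccc(OCc3ccccc3)c(OCc3ccccc3)c2O1 | intermediate
13 | sodium enolate of 12 (not isolated) | [Na+].[O-]C1=C[C@@H](c2ccc(OCc3ccc(OC)cc3)c(OCc3ccccc3)c2OCc2ccccc2)c2ccc(OCc3ccccc3)c(OCc3ccccc3)c2O1 | intermediate
14 | (3R,4S)-7,8-bis(benzyloxy)-3-hydroxy-4-ArL-3,4-dihydrocoumarin (3,4-trans) | O=C1[C@H](O)[C@@H](c2ccc(OCc3ccc(OC)cc3)c(OCc3ccccc3)c2OCc2ccccc2)c2ccc(OCc3ccccc3)c(OCc3ccccc3)c2O1 | intermediate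
15 | (3R,4S)-3,7,8-tris(benzyloxy)-4-ArL-3,4-dihydrocoumarin | O=C1[C@H](OCc2ccccc2)[C@@H](c2ccc(OCc3ccc(OC)cc3)c(OCc3ccccc3)c2OCc2ccccc2)c2ccc(OCc3ccccc3)c(OCc3ccccc3)c2O1 | intermediate
16 | 1-(benzyloxy)-4-bromobenzene | Brc1ccc(OCc2ccccc2)cc1 | starting material
17 | 4-(benzyloxy)phenylmagnesium bromide (not isolated) | Br[Mg]c1ccc(OCc2ccccc2)cc1 | intermediate
18 | (2R,3R)-2-(benzyloxy)-3-[3,4-bis(benzyloxy)-2-hydroxyphenyl]-3-ArL-N-methoxy-N-methylpropanamide (not isolated) | CON(C)C(=O)[C@H](OCc1ccccc1)[C@@H](c1ccc(OCc2ccc(OC)cc2)c(OCc2ccccc2)c1OCc1ccccc1)c1ccc(OCc2ccccc2)c(OCc2ccccc2)c1O | intermediate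
19 | (2R,3R)-2-(benzyloxy)-1-[4-(benzyloxy)phenyl]-3-[3,4-bis(benzyloxy)-2-hydroxyphenyl]-3-ArL-propan-1-one | O=C(c1ccc(OCc2ccccc2)cc1)[C@H](OCc1ccccc1)[C@@H](c1ccc(OCc2ccc(OC)cc2)c(OCc2ccccc2)c1OCc1ccccc1)c1ccc(OCc2ccccc2)c(OCc2ccccc2)c1O | intermediate
20 | 2,3-bis(benzyloxy)-4-[(2S,3R,4S)-3,7,8-tris(benzyloxy)-2-(4-benzyloxyphenyl)chroman-4-yl]phenol | Oc1ccc([C@H]2c3ccc(OCc4ccccc4)c(OCc4ccccc4)c3O[C@@H](c3ccc(OCc4ccccc4)cc3)[C@@H]2OCc2ccccc2)c(OCc2ccccc2)c1OCc1ccccc1 | intermediate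
21 | 3,4-bis(benzyloxy)-5-Fl-2-hydroxybenzaldehyde | O=Cc1cc([C@H]2c3ccc(OCc4ccccc4)c(OCc4ccccc4)c3O[C@@H](c3ccc(OCc4ccccc4)cc3)[C@@H]2OCc2ccccc2)c(OCc2ccccc2)c(OCc2ccccc2)c1O | intermediate
22 | 3,4-bis(benzyloxy)-2-(TBSO)-5-Fl-benzaldehyde | O=Cc1cc([C@H]2c3ccc(OCc4ccccc4)c(OCc4ccccc4)c3O[C@@H](c3ccc(OCc4ccccc4)cc3)[C@@H]2OCc2ccccc2)c(OCc2ccccc2)c(OCc2ccccc2)c1O[Si](C)(C)C(C)(C)C | intermediate
23 | 1-(benzyloxy)-4-ethynylbenzene | C#Cc1ccc(OCc2ccccc2)cc1 | starting material
24 | methyl{[4-(benzyloxy)phenyl]ethynyl}zinc (not isolated) | C[Zn]C#Cc1ccc(OCc2ccccc2)cc1 | intermediate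
25 | (1S)-1-[3,4-bis(benzyloxy)-2-(TBSO)-5-Fl-phenyl]-3-[4-(benzyloxy)phenyl]prop-2-yn-1-ol | O[C@@H](C#Cc5ccc(OCc6ccccc6)cc5)c1cc([C@H]2c3ccc(OCc4ccccc4)c(OCc4ccccc4)c3O[C@@H](c3ccc(OCc4ccccc4)cc3)[C@@H]2OCc2ccccc2)c(OCc2ccccc2)c(OCc2ccccc2)c1O[Si](C)(C)C(C)(C)C | intermediate
26 | (1S)-1-[3,4-bis(benzyloxy)-2-(TBSO)-5-Fl-phenyl]-3-[4-(benzyloxy)phenyl]-1-(TBSO)prop-2-yne | CC(C)(C)[Si](C)(C)O[C@@H](C#Cc5ccc(OCc6ccccc6)cc5)c1cc([C@H]2c3ccc(OCc4ccccc4)c(OCc4ccccc4)c3O[C@@H](c3ccc(OCc4ccccc4)cc3)[C@@H]2OCc2ccccc2)c(OCc2ccccc2)c(OCc2ccccc2)c1O[Si](C)(C)C(C)(C)C | intermediate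
27 | (1S,2Z)-1-[3,4-bis(benzyloxy)-2-(TBSO)-5-Fl-phenyl]-3-[4-(benzyloxy)phenyl]-1-(TBSO)prop-2-ene | CC(C)(C)[Si](C)(C)O[C@@H](/C=C\c5ccc(OCc6ccccc6)cc5)c1cc([C@H]2c3ccc(OCc4ccccc4)c(OCc4ccccc4)c3O[C@@H](c3ccc(OCc4ccccc4)cc3)[C@@H]2OCc2ccccc2)c(OCc2ccccc2)c(OCc2ccccc2)c1O[Si](C)(C)C(C)(C)C | intermediate
28 | (1S,2S,3R)-3-[3,4-bis(benzyloxy)-2-(TBSO)-5-Fl-phenyl]-1-[4-(benzyloxy)phenyl]-3-(TBSO)propane-1,2-diol | CC(C)(C)[Si](C)(C)O[C@@H]([C@@H](O)[C@@H](O)c5ccc(OCc6ccccc6)cc5)c1cc([C@H]2c3ccc(OCc4ccccc4)c(OCc4ccccc4)c3O[C@@H](c3ccc(OCc4ccccc4)cc3)[C@@H]2OCc2ccccc2)c(OCc2ccccc2)c(OCc2ccccc2)c1O[Si](C)(C)C(C)(C)C | intermediate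
29 | (1S,2S,3R)-3-[3,4-bis(benzyloxy)-2-hydroxy-5-Fl-phenyl]-1-[4-(benzyloxy)phenyl]-3-(TBSO)propane-1,2-diol | CC(C)(C)[Si](C)(C)O[C@@H]([C@@H](O)[C@@H](O)c5ccc(OCc6ccccc6)cc5)c1cc([C@H]2c3ccc(OCc4ccccc4)c(OCc4ccccc4)c3O[C@@H](c3ccc(OCc4ccccc4)cc3)[C@@H]2OCc2ccccc2)c(OCc2ccccc2)c(OCc2ccccc2)c1O | intermediate
30 | (2R,3S,4R)-7,8-bis(benzyloxy)-2-[4-(benzyloxy)phenyl]-4-(TBSO)-6-Fl-chroman-3-ol (2,3-cis-3,4-cis) | c1ccccc1COc1ccc([C@H]2Oc3c(cc([C@H]4c5ccc(OCc6ccccc6)c(OCc6ccccc6)c5O[C@@H](c5ccc(OCc6ccccc6)cc5)[C@@H]4OCc4ccccc4)c(OCc4ccccc4)c3OCc3ccccc3)[C@@H](O[Si](C)(C)C(C)(C)C)[C@H]2O)cc1 | intermediate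
31 | (2R,3R,4R)-7,8-bis(benzyloxy)-2-[4-(benzyloxy)phenyl]-6-Fl-chroman-3,4-diol | c1ccccc1COc1ccc([C@H]2Oc3c(cc([C@H]4c5ccc(OCc6ccccc6)c(OCc6ccccc6)c5O[C@@H](c5ccc(OCc6ccccc6)cc5)[C@@H]4OCc4ccccc4)c(OCc4ccccc4)c3OCc3ccccc3)[C@@H](O)[C@H]2O)cc1 | intermediate
32 | (2R,3R,4R)-2-(4-hydroxyphenyl)-6-[(2S,3R,4S)-3,7,8-trihydroxy-2-(4-hydroxyphenyl)chroman-4-yl]chroman-3,4,7,8-tetrol | Oc1ccc([C@H]2Oc3c(cc([C@H]4c5ccc(O)c(O)c5O[C@@H](c5ccc(O)cc5)[C@@H]4O)c(O)c3O)[C@@H](O)[C@H]2O)cc1 | target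

**Count and risks**
Total steps: 23. Longest linear sequence: 21 steps (steps 1–4 and 7–23, from 1 to 32); steps 5 and 6 form the side branch.

Most likely to fail, first: step 8. The alkene of 10 lies between two ortho-benzyloxy-substituted rings, so enantiofacial discrimination by the rhodium catalyst may be poor, and chelation by the ortho-alkoxy aldehyde may slow turnover. Fallback, from 10: cyclise without asymmetric induction using [Rh(dppe)]BF4 to racemic 6,7-bis(benzyloxy)-3-ArL-indan-1-one F1. Dehydrogenate this with IBX in DMSO at 70 °C to 6,7-bis(benzyloxy)-3-ArL-inden-1-one F2. Then set the stereocentre by copper-hydride conjugate reduction (Cu(OAc)2, DTBM-SEGPHOS as the enantiomer giving 11, polymethylhydrosiloxane, tBuOH, toluene), a reaction type established for β-aryl cyclic enones and coumarins. This returns to the route at 11.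

Second: step 21. The carbon attacked is a 4-benzyloxybenzylic carbinol next to a free hydroxyl, so the displacement may lose stereospecificity through ionisation or through prior epoxide formation from the vicinal diol, which would erode the 2,3-cis relationship. Fallback, from 29: heat with HC(OEt)3 and PPTS in 1,2-dichloroethane at 60 °C. The diol is tied up as the 2-ethoxy-1,3-dioxolane F4 (not isolated), whose dioxolan-2-ylium ion is opened at the benzylic carbon by the phenol with inversion, giving the 3-O-formate of 30, F5. Methanolysis (K2CO3, MeOH) returns to the route at 30.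

Third: step 13. The silane may reduce the aryl ketone before ring closure or open the newly formed benzylic C2–O1 bond, and PMB cleavage may be incomplete. Fallback, from 19: reduce the ketone with NaBH4 (THF/MeOH, 0 °C) to (2R,3R)-2-(benzyloxy)-1-[4-(benzyloxy)phenyl]-3-[3,4-bis(benzyloxy)-2-hydroxyphenyl]-3-ArL-propan-1-ol F3, as both C1 epimers. Treat F3 with CF3CO2H and anisole in CH2Cl2 at 0 °C. The 4-benzyloxybenzyl cation is captured by the phenol through the transition state with all three substituents equatorial, and the PMB group is transferred to anisole. This returns to the route at 20 with no silane present.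

**Further compounds**
F1 | step 8 | rac-6,7-bis(benzyloxy)-3-ArL-indan-1-one | O=C1CC(c2ccc(OCc3ccc(OC)cc3)c(OCc3ccccc3)c2OCc2ccccc2)c2ccc(OCc3ccccc3)c(OCc3ccccc3)c12
F2 | step 8 | 6,7-bis(benzyloxy)-3-ArL-inden-1-one | O=C1C=C(c2ccc(OCc3ccc(OC)cc3)c(OCc3ccccc3)c2OCc2ccccc2)c2ccc(OCc3ccccc3)c(OCc3ccccc3)c12
F3 | step 13 | (2R,3R)-2-(benzyloxy)-1-[4-(benzyloxy)phenyl]-3-[3,4-bis(benzyloxy)-2-hydroxyphenyl]-3-ArL-propan-1-ol (C1 epimers) | OC(c1ccc(OCc2ccccc2)cc1)[C@H](OCc1ccccc1)[C@@H](c1ccc(OCc2ccc(OC)cc2)c(OCc2ccccc2)c1OCc1ccccc1)c1ccc(OCc2ccccc2)c(OCc2ccccc2)c1O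
F4 | step 21 | 2-ethoxy-1,3-dioxolane (cyclic orthoformate) of diol 29 | CC(C)(C)[Si](C)(C)O[C@@H]([C@H]7OC(OCC)O[C@H]7c5ccc(OCc6ccccc6)cc5)c1cc([C@H]2c3ccc(OCc4ccccc4)c(OCc4ccccc4)c3O[C@@H](c3ccc(OCc4ccccc4)cc3)[C@@H]2OCc2ccccc2)c(OCc2ccccc2)c(OCc2ccccc2)c1O
F5 | step 21 | 3-O-formate of 30 | c1ccccc1COc1ccc([C@H]2Oc3c(cc([C@H]4c5ccc(OCc6ccccc6)c(OCc6ccccc6)c5O[C@@H](c5ccc(OCc6ccccc6)cc5)[C@@H]4OCc4ccccc4)c(OCc4ccccc4)c3OCc3ccccc3)[C@@H](O[Si](C)(C)C(C)(C)C)[C@H]2OC=O)cc1
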